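Ring C of the 2H-chromene is cut at C8a–O1, C4a–C4 and O1–C2, leaving a ring A aryne (C4a≡C8a) and a 2-arylacrolein that carries ring B. The step exploits the fact that C4a lies ortho to the C5 methoxy group while C8a must bear O1: the methoxy-polarised aryne accepts the aldehyde oxygen at C8a and bonds C4a to the carbonyl carbon, and the benzoxete opens to an o-quinone methide that closes ring C by oxa-6π electrocyclisation, all in one operation. The aryne precursor is an ortho-trimethylsilyl aryl triflate (silicon on C4a, triflate on C8a) bearing OMe, prenyl and one pivalate; the enal bears two pivalates.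

Key step: step 12

Remark: chromene numbering (O1, C2, C3, C4, C4a, C5 to C8, C8a) is used for the ring A and ring C atoms throughout. The target has no stereocentre; the one transient stereocentre (C4 of the benzoxete) is racemic and is destroyed on ring opening.

Step 1
Reactants: 1 1,3-dimethoxybenzene; 2 1-bromo-3-methylbut-2-ene (prenyl bromide)
Product: 4 1,3-dimethoxy-2-(3-methylbut-2-enyl)benzene, via 2,6-dimethoxyphenyllithium 3 (not isolated)
Conditions: n-BuLi, THF, 0 °C to rt; then CuBr·SMe2 (5 mol%), 2, −20 °C to rt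
Reagents that add atoms: none
Why: Directed ortho-metalation, in which the two methoxy groups jointly direct lithiation to C2, followed by copper-catalysed SN2 alkylation of the aryllithium by the primary allylic bromide, should give the linear prenyl arene.

Step 2
Reactants: 4 1,3-dimethoxy-2-(3-methylbut-2-enyl)benzene
Product: 5 3-methoxy-2-(3-methylbut-2-enyl)phenol
Conditions: NaSEt, DMF, 130 °C; aq. HCl work-up
Reagents that add atoms: none
Why: Thiolate SN2 O-demethylation of an aryl methyl ether should stop at the monophenol because the aryloxide formed by the first cleavage deactivates the second ether, and the soft, weakly basic thiolate leaves the prenyl alkene alone.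

Step 3
Reactants: 5 3-methoxy-2-(3-methylbut-2-enyl)phenol
Product: 6 [3-methoxy-2-(3-methylbut-2-enyl)phenoxy]triisopropylsilane
Conditions: TIPSCl, imidazole, DMF, rt
Reagents that add atoms: chlorotriisopropylsilane, CC(C)[Si](Cl)(C(C)C)C(C)C
Why: Standard silylation of a phenol; the bulky, non-coordinating TIPS ether is chosen because it survives butyllithium and shields the neighbouring ring position in step 6.

Step 4
Reactants: 6 [3-methoxy-2-(3-methylbut-2-enyl)phenoxy]triisopropylsilane
Product: 8 3-methoxy-4-(3-methylbut-2-enyl)-5-(triisopropylsilyloxy)phenol, via aryl pinacol boronate 7 (not isolated)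
Conditions: [Ir(OMe)(cod)]2 (1.5 mol%), 4,4'-di-tert-butyl-2,2'-bipyridine (3 mol%), B2pin2, THF, 65 °C; then NaBO3·4H2O, THF–H2O, rt
Reagents that add atoms: sodium perborate, [Na+].[O-]OB=O (supplies the phenol oxygen); bis(pinacolato)diboron, CC1(C)OB(OC1(C)C)B1OC(C)(C)C(C)(C)O1 (supplies the boryl group of 7)
Why: Sterically governed iridium-catalysed aromatic C–H borylation should occur only at the one ring C–H not flanked by a substituent (meta to both oxygens, para to prenyl), the trisubstituted alkene being a poor substrate for the catalyst, and perborate oxidation of the aryl boronate then gives the phenol without touching alkene or silyl ether.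

Step 5
Reactants: 8 3-methoxy-4-(3-methylbut-2-enyl)-5-(triisopropylsilyloxy)phenol
Product: 9 3-methoxy-4-(3-methylbut-2-enyl)-5-(triisopropylsilyloxy)phenyl N-isopropylcarbamate
Conditions: i-PrNCO, Et3N (cat.), CH2Cl2, rt
Reagents that add atoms: isopropyl isocyanate, CC(C)N=C=O
Why: Amine-catalysed addition of the phenol to the isocyanate gives the N-monoalkyl carbamate, which after N-silylation is a strong ortho-director and later departs under mild E1cB conditions.

Step 6
Reactants: 9 3-methoxy-4-(3-methylbut-2-enyl)-5-(triisopropylsilyloxy)phenyl N-isopropylcarbamate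
Product: 13 3-methoxy-4-(3-methylbut-2-enyl)-5-(triisopropylsilyloxy)-2-(trimethylsilyl)phenyl N-isopropylcarbamate, via N-silyl carbamate 10 (not isolated), via aryllithium 11 (not isolated), via N-silyl C-silyl carbamate 12 (not isolated)
Conditions: TBSOTf, TMEDA, Et2O, 0 °C to rt; then TMEDA, n-BuLi, −78 °C; TMSCl, −78 °C to rt; aq. NaHSO4 work-up
Reagents that add atoms: chlorotrimethylsilane, C[Si](C)(C)Cl; tert-butyldimethylsilyl triflate, CC(C)(C)[Si](C)(C)OS(=O)(=O)C(F)(F)F (silicon carried on nitrogen in 10 to 12 only)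
Why: Directed ortho-metalation of the N-silylated carbamate should take place at the ring carbon between the carbamate and methoxy oxygens (cooperative direction), the other ortho position being blocked by the TIPS ether, and TMSCl trapping followed by acidic N–Si cleavage gives the ortho-silyl carbamate.

Step 7
Reactants: 13 3-methoxy-4-(3-methylbut-2-enyl)-5-(triisopropylsilyloxy)-2-(trimethylsilyl)phenyl N-isopropylcarbamate
Product: 15 3-methoxy-4-(3-methylbut-2-enyl)-5-(pivaloyloxy)-2-(trimethylsilyl)phenyl N-isopropylcarbamate, via ammonium phenoxide 14 (not isolated)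
Conditions: Bu4NF (TBAF, 1.05 equiv), THF, 0 °C; then PivCl, Et3N (buffer), DMAP (cat.), 0 °C to rt
Reagents that add atoms: pivaloyl chloride, CC(C)(C)C(=O)Cl
Why: Fluoride cleaves the aryl O–Si bond much faster than the aryl C–SiMe3 bond at 0 °C and the naked phenoxide is acylated in the same flask, so the lithiation-stable silyl ether is exchanged for a fluoride-stable pivalate before the aryne precursor is completed.

Step 8
Reactants: 15 3-methoxy-4-(3-methylbut-2-enyl)-5-(pivaloyloxy)-2-(trimethylsilyl)phenyl N-isopropylcarbamate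
Product: 17 3-methoxy-4-(3-methylbut-2-enyl)-5-(pivaloyloxy)-2-(trimethylsilyl)phenyl trifluoromethanesulfonate, via ortho-silyl phenol 16 (not isolated)
Conditions: DBU, Et2NH, MeCN, 40 °C; then PhNTf2, rt
Reagents that add atoms: N-phenylbis(trifluoromethanesulfonimide), O=S(=O)(N(c1ccccc1)S(=O)(=O)C(F)(F)F)C(F)(F)F
Why: DBU deprotonates the carbamate N–H and the aryloxide is expelled (E1cB) while diethylamine scavenges the isocyanate, after which PhNTf2 triflates the ortho-silyl phenoxide in the same pot; the hindered pivalate should tolerate the secondary amine at this temperature.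

Step 9
Reactants: 18 4-bromobenzene-1,3-diol
Product: 19 4-bromo-1,3-phenylene bis(2,2-dimethylpropanoate)
Conditions: PivCl, Et3N, DMAP (cat.), CH2Cl2, 0 °C to rt
Reagents that add atoms: pivaloyl chloride, CC(C)(C)C(=O)Cl
Why: DMAP-catalysed acylation of both phenols installs the same fluoride-stable ester that ring A carries.

Step 10
Reactants: 19 4-bromo-1,3-phenylene bis(2,2-dimethylpropanoate); 20 4,4,5,5-tetramethyl-2-(prop-1-en-2-yl)-1,3,2-dioxaborolane
Product: 21 4-(prop-1-en-2-yl)-1,3-phenylene bis(2,2-dimethylpropanoate)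
Conditions: Pd(OAc)2 (2 mol%), SPhos (4 mol%), K3PO4, toluene–H2O, 60 °C
Reagents that add atoms: none
Why: Suzuki–Miyaura coupling (oxidative addition of the aryl bromide to zerovalent palladium, transmetalation of the isopropenyl boronate, reductive elimination); aryl pivalates are inert to palladium and should survive the mild phosphate base.

Step 11
Reactants: 21 4-(prop-1-en-2-yl)-1,3-phenylene bis(2,2-dimethylpropanoate)
Product: 22 2-[2,4-bis(pivaloyloxy)phenyl]prop-2-enal
Conditions: SeO2, 1,4-dioxane, 95 °C; product kept cold in solution with BHT and used promptly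
Reagents that add atoms: selenium dioxide, O=[Se]=O
Why: Selenium dioxide allylic oxidation (ene reaction, 2,3-sigmatropic shift, then oxidation of the allylic alcohol) at the only allylic position, the methyl group of the α-methylstyrene, should give the 2-arylacrolein.

Step 12
Reactants: 17 3-methoxy-4-(3-methylbut-2-enyl)-5-(pivaloyloxy)-2-(trimethylsilyl)phenyl trifluoromethanesulfonate; 22 2-[2,4-bis(pivaloyloxy)phenyl]prop-2-enal
Product: 26 3-[2,4-bis(pivaloyloxy)phenyl]-5-methoxy-6-(3-methylbut-2-enyl)-2H-chromen-7-yl pivalate, via aryne 23 (not isolated), via benzoxete 24 (not isolated), via o-quinone methide 25 (not isolated)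
Conditions: CsF (3 equiv), 22 (3 equiv), BHT (cat.), MeCN–toluene, rt to 40 °C, slow addition of 17
Reagents that add atoms: none
Why: Fluoride attacks silicon of 17 and triflate leaves to give aryne 23; the aldehyde oxygen of 22 adds to C8a and the C4a aryl anion collapses onto the carbonyl carbon (formal (2+2) addition), benzoxete 24 opens by 4π electrocyclic ring opening to o-quinone methide 25, and 25 closes ring C. The closest known reaction type is the fluoride-induced coupling of ortho-silylaryl triflates with aldehydes and formamides through benzoxetes and o-quinone methides, including its use with α,β-unsaturated aldehydes to give 2H-chromenes. Ring C, the only ring formed, closes by a thermal disrotatory oxa-6π electrocyclisation that makes O1–C2 and gives the chromene at its final oxidation level. No stereocentre is created, since the C4 centre of racemic 24 is erased on ring opening. The step needs regioselective addition to the unsymmetrical aryne: the inductive pull and triple-bond distortion caused by the C5 methoxy group make C8a the electrophilic terminus and place the carbanion at C4a, the para pivaloyloxy group exerting only a weak bias, and the same methoxy group pushes the alkenyl arm of 25 toward the carbonyl oxygen as closure requires. Excess enal and slow addition of 17 keep the aryne concentration low, so ene reaction at prenyl groups and capture of 25 by a second aryne should stay behind the intramolecular closure, and the pivalates withstand CsF.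

Step 13
Reactants: 26 3-[2,4-bis(pivaloyloxy)phenyl]-5-methoxy-6-(3-methylbut-2-enyl)-2H-chromen-7-yl pivalate
Product: 27 dehydroglyasperin C, 4-[7-hydroxy-5-methoxy-6-(3-methylbut-2-enyl)-2H-chromen-3-yl]benzene-1,3-diol
Conditions: i-Bu2AlH (8 equiv), CH2Cl2, −78 °C; aq. KNaC4H4O6 (potassium sodium tartrate) work-up under argon
Reagents that add atoms: none
Why: Hydride reduction of the three aryl pivalates at low temperature releases the phenols and neopentyl alcohol without acid or strong aqueous base, so the chromene double bond, the prenyl group next to a free phenol and the air-sensitive resorcinol unit should all survive.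

Compound list
1 | 1,3-dimethoxybenzene | COc1cccc(OC)c1 | starting material
2 | 1-bromo-3-methylbut-2-ene (prenyl bromide) | CC(C)=CCBr | starting material
3 | 2,6-dimethoxyphenyllithium | [Li]c1c(OC)cccc1OC | intermediate (not isolated)
4 | 1,3-dimethoxy-2-(3-methylbut-2-enyl)benzene | COc1cccc(OC)c1CC=C(C)C | intermediate
5 | 3-methoxy-2-(3-methylbut-2-enyl)phenol | COc1cccc(O)c1CC=C(C)C | intermediate
6 | [3-methoxy-2-(3-methylbut-2-enyl)phenoxy]triisopropylsilane | COc1cccc(O[Si](C(C)C)(C(C)C)C(C)C)c1CC=C(C)C | intermediate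
7 | 2-[3-methoxy-4-(3-methylbut-2-enyl)-5-(triisopropylsilyloxy)phenyl]-4,4,5,5-tetramethyl-1,3,2-dioxaborolane | COc1cc(B2OC(C)(C)C(C)(C)O2)cc(O[Si](C(C)C)(C(C)C)C(C)C)c1CC=C(C)C | intermediate (not isolated)
8 | 3-methoxy-4-(3-methylbut-2-enyl)-5-(triisopropylsilyloxy)phenol | COc1cc(O)cc(O[Si](C(C)C)(C(C)C)C(C)C)c1CC=C(C)C | intermediate
9 | 3-methoxy-4-(3-methylbut-2-enyl)-5-(triisopropylsilyloxy)phenyl N-isopropylcarbamate | COc1cc(OC(=O)NC(C)C)cc(O[Si](C(C)C)(C(C)C)C(C)C)c1CC=C(C)C | intermediate
10 | N-(tert-butyldimethylsilyl) derivative of carbamate 9 | COc1cc(OC(=O)N(C(C)C)[Si](C)(C)C(C)(C)C)cc(O[Si](C(C)C)(C(C)C)C(C)C)c1CC=C(C)C | intermediate (not isolated)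
11 | 2-lithio derivative of 10 (lithium on the ring carbon between the carbamate oxygen and OMe) | COc1c([Li])c(OC(=O)N(C(C)C)[Si](C)(C)C(C)(C)C)cc(O[Si](C(C)C)(C(C)C)C(C)C)c1CC=C(C)C | intermediate (not isolated)
12 | N-(tert-butyldimethylsilyl) derivative of carbamate 13 | COc1c([Si](C)(C)C)c(OC(=O)N(C(C)C)[Si](C)(C)C(C)(C)C)cc(O[Si](C(C)C)(C(C)C)C(C)C)c1CC=C(C)C | intermediate (not isolated)
13 | 3-methoxy-4-(3-methylbut-2-enyl)-5-(triisopropylsilyloxy)-2-(trimethylsilyl)phenyl N-isopropylcarbamate | COc1c([Si](C)(C)C)c(OC(=O)NC(C)C)cc(O[Si](C(C)C)(C(C)C)C(C)C)c1CC=C(C)C | intermediate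
14 | tetrabutylammonium 5-[(isopropylcarbamoyl)oxy]-3-methoxy-2-(3-methylbut-2-enyl)-4-(trimethylsilyl)phenoxide | CCCC[N+](CCCC)(CCCC)CCCC.COc1c([Si](C)(C)C)c(OC(=O)NC(C)C)cc([O-])c1CC=C(C)C | intermediate (not isolated)
15 | 3-methoxy-4-(3-methylbut-2-enyl)-5-(pivaloyloxy)-2-(trimethylsilyl)phenyl N-isopropylcarbamate | COc1c([Si](C)(C)C)c(OC(=O)NC(C)C)cc(OC(=O)C(C)(C)C)c1CC=C(C)C | intermediate
16 | 5-hydroxy-3-methoxy-2-(3-methylbut-2-enyl)-4-(trimethylsilyl)phenyl pivalate | COc1c([Si](C)(C)C)c(O)cc(OC(=O)C(C)(C)C)c1CC=C(C)C | intermediate (not isolated)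
17 | 3-methoxy-4-(3-methylbut-2-enyl)-5-(pivaloyloxy)-2-(trimethylsilyl)phenyl trifluoromethanesulfonate | COc1c(CC=C(C)C)c(OC(=O)C(C)(C)C)cc(OS(=O)(=O)C(F)(F)F)c1[Si](C)(C)C | intermediate
18 | 4-bromobenzene-1,3-diol | Oc1ccc(Br)c(O)c1 | starting material
19 | 4-bromo-1,3-phenylene bis(2,2-dimethylpropanoate) | CC(C)(C)C(=O)Oc1ccc(Br)c(OC(=O)C(C)(C)C)c1 | intermediate
20 | 4,4,5,5-tetramethyl-2-(prop-1-en-2-yl)-1,3,2-dioxaborolane | CC(=C)B1OC(C)(C)C(C)(C)O1 | starting material
21 | 4-(prop-1-en-2-yl)-1,3-phenylene bis(2,2-dimethylpropanoate) | C=C(C)c1ccc(OC(=O)C(C)(C)C)cc1OC(=O)C(C)(C)C | intermediate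
22 | 2-[2,4-bis(pivaloyloxy)phenyl]prop-2-enal | C=C(C=O)c1ccc(OC(=O)C(C)(C)C)cc1OC(=O)C(C)(C)C | intermediate
23 | 3-methoxy-4-(3-methylbut-2-enyl)-5-(pivaloyloxy)benzyne (triple bond C4a≡C8a) | COC1=C(CC=C(C)C)C(OC(=O)C(C)(C)C)=CC#C1 | intermediate (not isolated)
24 | racemic benzoxete: four-membered ring C8a–O–C4–C4a, C4 bearing H and the 1-[2,4-bis(pivaloyloxy)phenyl]vinyl group | COc1c(CC=C(C)C)c(OC(=O)C(C)(C)C)cc2OC(C(=C)c3ccc(OC(=O)C(C)(C)C)cc3OC(=O)C(C)(C)C)c12 | intermediate (not isolated)
25 | o-quinone methide: C8a=O, exocyclic (Z)-C4a=C4 carrying the 2-arylvinyl arm on the side of the carbonyl oxygen | O=C1C=C(OC(=O)C(C)(C)C)C(CC=C(C)C)=C(OC)/C1=C/C(=C)c1ccc(OC(=O)C(C)(C)C)cc1OC(=O)C(C)(C)C | intermediate (not isolated)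
26 | 3-[2,4-bis(pivaloyloxy)phenyl]-5-methoxy-6-(3-methylbut-2-enyl)-2H-chromen-7-yl pivalate (tripivalate of dehydroglyasperin C) | COc1c2c(cc(OC(=O)C(C)(C)C)c1CC=C(C)C)OCC(c1ccc(OC(=O)C(C)(C)C)cc1OC(=O)C(C)(C)C)=C2 | intermediate
27 | dehydroglyasperin C, 4-[7-hydroxy-5-methoxy-6-(3-methylbut-2-enyl)-2H-chromen-3-yl]benzene-1,3-diol | COc1c2c(cc(O)c1CC=C(C)C)OCC(c1ccc(O)cc1O)=C2 | target

Total step count: 13 steps.
Longest linear sequence: 10 steps (steps 1 to 8, then 12 and 13); the enal branch has 3 steps (9 to 11).

Steps most likely to fail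

Step 12. The fluoride may trigger anionic oligomerisation of the 2-arylacrolein. The zwitterion may also close at the unsubstituted β-carbon instead of the carbonyl carbon, which would lead to the 4H-chromene isomer, and aryne ene reaction at a prenyl group may compete. Fallback (aryllithium addition, then dehydrative electrocyclisation): it sets out from carbamate 9 and enal 22 and comes back at 26. Carbamate 9 is N-silylated and lithiated exactly as in step 6, and aryllithium 11 is quenched at −78 °C with enal 22 instead of TMSCl. 1,2-Addition to the aldehyde, which is far faster than attack on the hindered pivalates, and acidic work-up should give the racemic 2-[1-hydroxy-2-arylallyl]aryl carbamate F1. DBU and Et2NH in MeCN at 40 °C remove the carbamate to give the ortho-hydroxybenzyl alcohol F2. Warming F2 in toluene (80 to 110 °C) should expel water to give the same kind of o-quinone methide, which closes by oxa-6π electrocyclisation to the 7-O-TIPS chromene dipivalate F3. Bu4NF followed by PivCl, as in step 7, converts F3 into 26.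

Step 4. The prenyl alkene may bind to or react at the iridium catalyst (hydroboration by the pinacolborane formed, or catalyst inhibition), so that aromatic borylation stalls or the side chain is consumed. Fallback (halide-based borylation): it sets out from prenyl bromide 2 and comes back at boronate 7, hence phenol 8. Commercial 1-chloro-3,5-dimethoxybenzene F4 is lithiated between its two methoxy groups (n-BuLi, THF, 0 °C) and alkylated with 2 under CuBr·SMe2 catalysis to give 5-chloro-1,3-dimethoxy-2-(3-methylbut-2-enyl)benzene F5. NaSEt in DMF removes one methyl group to give 5-chloro-3-methoxy-2-(3-methylbut-2-enyl)phenol F6, and TIPSCl with imidazole gives the silyl ether F7. Miyaura borylation of the aryl chloride at zerovalent palladium (Pd2(dba)3, XPhos, B2pin2, KOAc, 1,4-dioxane, 100 °C), which tolerates trisubstituted alkenes, should give 7, which is oxidised with NaBO3·4H2O as in step 4 to 8.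

Step 11. The hot selenium dioxide oxidation may stall at the allylic alcohol, over-oxidise, or lose the acrolein to oligomerisation during the reaction and its work-up. Fallback (arylacetaldehyde methylenation): it sets out from aryl bromide 19 and comes back at 22. Suzuki–Miyaura coupling of 19 with commercial (E)-2-(2-ethoxyvinyl)-4,4,5,5-tetramethyl-1,3,2-dioxaborolane (Pd(OAc)2, SPhos, K3PO4, toluene–H2O, 60 °C) should give the aryl enol ether, (E)-4-(2-ethoxyvinyl)-1,3-phenylene bis(2,2-dimethylpropanoate) F8. Brief treatment with dilute aq. HCl in THF at rt hydrolyses it to 2-[2,4-bis(pivaloyloxy)phenyl]acetaldehyde F9. Mannich-type α-methylenation of F9 with N,N-dimethylmethyleneiminium iodide and Et3N in CH2Cl2 at rt (aminomethylation, then loss of dimethylamine) gives 22 under mild, non-oxidising conditions.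

Further compounds
F1 | step 12 | racemic 2-{1-hydroxy-2-[2,4-bis(pivaloyloxy)phenyl]prop-2-enyl}-3-methoxy-4-(3-methylbut-2-enyl)-5-(triisopropylsilyloxy)phenyl N-isopropylcarbamate | CC(C)NC(=O)Oc1cc(O[Si](C(C)C)(C(C)C)C(C)C)c(CC=C(C)C)c(OC)c1C(O)C(=C)c1ccc(OC(=O)C(C)(C)C)cc1OC(=O)C(C)(C)C
F2 | step 12 | racemic 4-{3-hydroxy-3-[2-hydroxy-6-methoxy-5-(3-methylbut-2-enyl)-4-(triisopropylsilyloxy)phenyl]prop-1-en-2-yl}-1,3-phenylene bis(2,2-dimethylpropanoate) | Oc1cc(O[Si](C(C)C)(C(C)C)C(C)C)c(CC=C(C)C)c(OC)c1C(O)C(=C)c1ccc(OC(=O)C(C)(C)C)cc1OC(=O)C(C)(C)C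
F3 | step 12 | 4-[5-methoxy-6-(3-methylbut-2-enyl)-7-(triisopropylsilyloxy)-2H-chromen-3-yl]-1,3-phenylene bis(2,2-dimethylpropanoate) | COc1c2c(cc(O[Si](C(C)C)(C(C)C)C(C)C)c1CC=C(C)C)OCC(c1ccc(OC(=O)C(C)(C)C)cc1OC(=O)C(C)(C)C)=C2
F4 | step 4 | 1-chloro-3,5-dimethoxybenzene | COc1cc(Cl)cc(OC)c1
F5 | step 4 | 5-chloro-1,3-dimethoxy-2-(3-methylbut-2-enyl)benzene | COc1cc(Cl)cc(OC)c1CC=C(C)C
F6 | step 4 | 5-chloro-3-methoxy-2-(3-methylbut-2-enyl)phenol | COc1cc(Cl)cc(O)c1CC=C(C)C
F7 | step 4 | [5-chloro-3-methoxy-2-(3-methylbut-2-enyl)phenoxy]triisopropylsilane | COc1cc(Cl)cc(O[Si](C(C)C)(C(C)C)C(C)C)c1CC=C(C)C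
F8 | step 11 | (E)-4-(2-ethoxyvinyl)-1,3-phenylene bis(2,2-dimethylpropanoate) | CCO/C=C/c1ccc(OC(=O)C(C)(C)C)cc1OC(=O)C(C)(C)C
F9 | step 11 | 2-[2,4-bis(pivaloyloxy)phenyl]acetaldehyde | O=CCc1ccc(OC(=O)C(C)(C)C)cc1OC(=O)C(C)(C)C
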